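## Retrosynthetic overview

1. The target is reached by C15 desilylation and late allylic oxidation of the C14 methyl to the enal; both angelates are put on a free 8,9-diol in one operation.
2. Key disconnection, C7–C8: a SmI2 ketyl radical from a C8 aldehyde adds to the β-carbon of a 3-(methoxymethyl)butenolide and methoxide is expelled. This closes the ten-membered ring, sets C7 and C8, and unveils the exo-methylene lactone.
3. The butenolide comes from an enal by asymmetric alkynylation (sets C6), trans-hydroalumination/iodination and carbonylative lactonisation.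
4. C1=C10 comes from a Z-selective Wittig reaction of a chiral-pool α-silyloxy methyl ketone (sets C9); C4=C5 from hydroalumination/iodination of mono-protected butynediol and a Negishi coupling.
5. Ring order: butenolide first (step 11), ten-membered carbocycle second (step 13).

Assumption: atoms are tracked with germacrane numbering (C1–C15; lactone O on C6, esters on C8 and C9, C14 = formyl carbon, C15 = hydroxymethyl carbon); the (S,S)-ProPhenol–zinc catalyst is taken to give the 6R carbinol in step 9 (the mirror-image ligand is used if the facial sense proves opposite).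

## Route

Step 1
Reactants: 1 but-2-yne-1,4-diol
Product: 2 4-[(tert-butyldiphenylsilyl)oxy]but-2-yn-1-ol
Conditions: NaH (1.0 equiv), THF, 0 °C; then TBDPSCl (1.0 equiv), 0 °C → rt
Reagents that add atoms: tert-butyl(chloro)diphenylsilane, CC(C)(C)[Si](Cl)(c1ccccc1)c1ccccc1
Why: Monosilylation of a symmetrical diol through its monosodium alkoxide leaves one free hydroxyl (future C6, the directing group) and protects the other (future C15).

Step 2
Reactants: 2 4-[(tert-butyldiphenylsilyl)oxy]but-2-yn-1-ol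
Product: 4 (2Z)-4-[(tert-butyldiphenylsilyl)oxy]-3-iodobut-2-en-1-ol, via cyclic alkenylaluminate 3 (not isolated)
Conditions: NaAlH2(OCH2CH2OCH3)2 (1.5 equiv), THF, 0 °C; then iodine, THF, −78 °C
Reagents that add atoms: iodine, [I][I]
Why: Hydroxyl-directed trans-hydroalumination of the 2-alkyn-1-ol puts aluminium on the distal alkyne carbon (C4) in a five-membered oxa-aluminacycle, and iodinolysis with retention gives the Z-vinyl iodide (iodine cis to CH2OH), which fixes the C4=C5 geometry.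

Step 3
Reactants: 4 (2Z)-4-[(tert-butyldiphenylsilyl)oxy]-3-iodobut-2-en-1-ol; 5 1-bromo-3-chloropropane
Product: 7 (2E)-3-{[(tert-butyldiphenylsilyl)oxy]methyl}-6-chlorohex-2-en-1-ol, via organozinc 6 (not isolated)
Conditions: 5, Zn dust, LiCl, THF, 40 °C; then 4, Pd(PPh3)4 (5 mol%), THF, 25 → 40 °C
Reagents that add atoms: none
Why: Negishi sp2–sp3 cross-coupling of the alkenyl iodide with the alkylzinc halide proceeds with retention of alkene geometry (C3 chain cis to C6) and tolerates the free hydroxyl and the alkyl chloride.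

Step 4
Reactants: 7 (2E)-3-{[(tert-butyldiphenylsilyl)oxy]methyl}-6-chlorohex-2-en-1-ol
Product: 9 [(4E)-4-{[(tert-butyldiphenylsilyl)oxy]methyl}-6-hydroxyhex-4-en-1-yl]triphenylphosphonium iodide, via primary iodide 8 (not isolated)
Conditions: NaI (1.5 equiv), PPh3 (1.2 equiv), MeCN, reflux
Reagents that add atoms: triphenylphosphine, c1ccc(cc1)P(c1ccccc1)c1ccccc1; sodium iodide, [Na+].[I-]
Why: In situ Finkelstein exchange followed by SN2 quaternisation of PPh3 gives the Wittig salt without touching the allylic alcohol or the silyl ether.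

Step 5
Reactants: 10 (2S)-but-3-ene-1,2-diol
Product: 11 (2S)-1,2-bis[(triethylsilyl)oxy]but-3-ene
Conditions: TESCl (2.3 equiv), imidazole, CH2Cl2, 0 °C → rt
Reagents that add atoms: chlorotriethylsilane, CC[Si](Cl)(CC)CC
Why: Standard bis-silylation of the chiral-pool diol (source of C9); TES is chosen because a primary TES ether can later be oxidised directly to an aldehyde next to a secondary one.

Step 6
Reactants: 11 (2S)-1,2-bis[(triethylsilyl)oxy]but-3-ene
Product: 12 (3R)-3,4-bis[(triethylsilyl)oxy]butan-2-one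
Conditions: PdCl2(quinox) (5 mol%; quinox = 2-(4,5-dihydrooxazol-2-yl)quinoline), AgSbF6 (12 mol%), aq. t-BuOOH, CH2Cl2, 0 °C → rt
Reagents that add atoms: tert-butyl hydroperoxide, CC(C)(C)OO
Why: Catalyst-controlled Tsuji–Wacker oxidation of the protected allylic alcohol gives the methyl ketone without touching the adjacent stereocentre (the descriptor changes from S to R only through CIP priorities).

Step 7
Reactants: 9 [(4E)-4-{[(tert-butyldiphenylsilyl)oxy]methyl}-6-hydroxyhex-4-en-1-yl]triphenylphosphonium iodide; 12 (3R)-3,4-bis[(triethylsilyl)oxy]butan-2-one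
Product: 14 (2E,6Z,8S)-3-{[(tert-butyldiphenylsilyl)oxy]methyl}-7-methyl-8,9-bis[(triethylsilyl)oxy]nona-2,6-dien-1-ol, via phosphonium ylide 13 (not isolated)
Conditions: 9, NaN(SiMe3)2 (2.1 equiv), THF, −78 → 0 °C; then 12, −78 → −20 °C
Reagents that add atoms: none
Why: Wittig olefination of an α-oxygenated methyl ketone with an unstabilised ylide is strongly Z-selective for the trisubstituted alkene (ylide chain cis to the oxygen-bearing carbon C9), and the C9 stereocentre is carried through unchanged.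

Step 8
Reactants: 14 (2E,6Z,8S)-3-{[(tert-butyldiphenylsilyl)oxy]methyl}-7-methyl-8,9-bis[(triethylsilyl)oxy]nona-2,6-dien-1-ol
Product: 15 (2E,6Z,8S)-3-{[(tert-butyldiphenylsilyl)oxy]methyl}-7-methyl-8,9-bis[(triethylsilyl)oxy]nona-2,6-dienal
Conditions: MnO2 (15 equiv), CH2Cl2, rt
Reagents that add atoms: none
Why: MnO2 oxidises only the primary allylic alcohol, under neutral conditions that preserve the alkene geometry and all silyl ethers.

Step 9
Reactants: 15 (2E,6Z,8S)-3-{[(tert-butyldiphenylsilyl)oxy]methyl}-7-methyl-8,9-bis[(triethylsilyl)oxy]nona-2,6-dienal; 16 3-methoxyprop-1-yne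
Product: 18 (4R,5E,9Z,11S)-6-{[(tert-butyldiphenylsilyl)oxy]methyl}-1-methoxy-10-methyl-11,12-bis[(triethylsilyl)oxy]dodeca-5,9-dien-2-yn-4-ol, via alkynylzinc 17 (not isolated)
Conditions: 16 (3 equiv), Zn(CH3)2 (3 equiv), (S,S)-ProPhenol (20 mol%), Ph3P=O (40 mol%), toluene, 0 °C
Reagents that add atoms: none
Why: Zinc–ProPhenol catalysed asymmetric alkynylation of the enal sets the C6 carbinol centre (R) by catalyst control and supplies C7, C11 and C13.

Step 10
Reactants: 18 (4R,5E,9Z,11S)-6-{[(tert-butyldiphenylsilyl)oxy]methyl}-1-methoxy-10-methyl-11,12-bis[(triethylsilyl)oxy]dodeca-5,9-dien-2-yn-4-ol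
Product: 20 (2Z,4R,5E,9Z,11S)-6-{[(tert-butyldiphenylsilyl)oxy]methyl}-2-iodo-1-methoxy-10-methyl-11,12-bis[(triethylsilyl)oxy]dodeca-2,5,9-trien-4-ol, via cyclic alkenylaluminate 19 (not isolated)
Conditions: NaAlH2(OCH2CH2OCH3)2 (1.6 equiv), THF, 0 °C; then iodine, THF, −78 °C
Reagents that add atoms: iodine, [I][I]
Why: The same hydroxyl-directed trans-hydroalumination/iodination as in step 2 gives the Z-γ-iodo allylic alcohol with iodine cis to the carbinol carbon, and keeping the aluminate at or below 0 °C avoids loss of methoxide to an allene.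

Step 11
Reactants: 20 (2Z,4R,5E,9Z,11S)-6-{[(tert-butyldiphenylsilyl)oxy]methyl}-2-iodo-1-methoxy-10-methyl-11,12-bis[(triethylsilyl)oxy]dodeca-2,5,9-trien-4-ol
Product: 21 (5R)-5-[(1E,5Z,7S)-2-{[(tert-butyldiphenylsilyl)oxy]methyl}-6-methyl-7,8-bis[(triethylsilyl)oxy]octa-1,5-dien-1-yl]-3-(methoxymethyl)furan-2(5H)-one
Conditions: PdCl2(PPh3)2 (5 mol%), CO (1 atm), i-Pr2NEt, THF, 45 °C
Reagents that add atoms: carbon monoxide, [C-]#[O+]
Why: Palladium-catalysed carbonylative lactonisation (oxidative addition to the vinyl iodide, CO insertion, capture of the acylpalladium by the cis hydroxyl) closes the butenolide and supplies C12 with C6 untouched.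

Step 12
Reactants: 21 (5R)-5-[(1E,5Z,7S)-2-{[(tert-butyldiphenylsilyl)oxy]methyl}-6-methyl-7,8-bis[(triethylsilyl)oxy]octa-1,5-dien-1-yl]-3-(methoxymethyl)furan-2(5H)-one
Product: 22 (2S,3Z,7E)-7-{[(tert-butyldiphenylsilyl)oxy]methyl}-8-[(2R)-4-(methoxymethyl)-5-oxo-2,5-dihydrofuran-2-yl]-3-methyl-2-[(triethylsilyl)oxy]octa-3,7-dienal
Conditions: (COCl)2, DMSO, CH2Cl2, −78 → −40 °C; then Et3N, −78 → −20 °C; used crude
Reagents that add atoms: none
Why: Under Swern conditions a primary TES ether is converted directly into the aldehyde while the secondary TES ether, the TBDPS ether and the butenolide survive, and cold addition of base avoids epimerisation at C9 and C6.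

Step 13
Reactants: 22 (2S,3Z,7E)-7-{[(tert-butyldiphenylsilyl)oxy]methyl}-8-[(2R)-4-(methoxymethyl)-5-oxo-2,5-dihydrofuran-2-yl]-3-methyl-2-[(triethylsilyl)oxy]octa-3,7-dienal
Product: 24 (6R,7R,8S,9S)-15-[(tert-butyldiphenylsilyl)oxy]-8,9-dihydroxygermacra-1(10)Z,4E,11(13)-trien-12,6-olide, via TES-protected macrocyclic alcohol 23 (not isolated)
Conditions: SmI2 (2.2 equiv, 0.1 M in THF) added over 2 h to 22 (2 mM) and HMPA (8 equiv) in THF, −40 °C; then 1 M HCl, THF, 0 °C → rt
Reagents that add atoms: none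
Why: Proposed new method: one-electron reduction of the aldehyde gives a ketyl radical that adds in a 10-exo closure to the butenolide β-carbon C7 anti to the C6 substituent (trans-fused lactone), a second electron gives the samarium enolate which expels methoxide (E1cB) to unveil the exo-methylene, and C8 is expected threo to C9 from an A(1,3)-strain model in which H9 eclipses the bulky samarium-bound oxygen and the new bond forms anti to the OTES group; the closest known reaction types are SmI2 ketyl–olefin cyclisation followed by β-elimination and intermolecular ketyl additions to butenolides.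

Step 14
Reactants: 24 (6R,7R,8S,9S)-15-[(tert-butyldiphenylsilyl)oxy]-8,9-dihydroxygermacra-1(10)Z,4E,11(13)-trien-12,6-olide; 25 angelic acid [(2Z)-2-methylbut-2-enoic acid]
Product: 27 (6R,7S,8S,9S)-8,9-bis(angeloyloxy)-15-[(tert-butyldiphenylsilyl)oxy]germacra-1(10)Z,4E,11(13)-trien-12,6-olide, via mixed anhydride 26 (not isolated)
Conditions: 25 (6 equiv), 2,4,6-trichlorobenzoyl chloride (6 equiv), Et3N, toluene, rt, filter; then 24, toluene, 75 °C (no DMAP)
Reagents that add atoms: none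
Why: Yamaguchi-type mixed-anhydride esterification without a nucleophilic catalyst acylates both secondary hydroxyls without Z→E isomerisation to tiglate, and no stereocentre is touched (C7 changes descriptor only through CIP priorities).

Step 15
Reactants: 27 (6R,7S,8S,9S)-8,9-bis(angeloyloxy)-15-[(tert-butyldiphenylsilyl)oxy]germacra-1(10)Z,4E,11(13)-trien-12,6-olide
Product: 29 (6R,7S,8S,9S)-8,9-bis(angeloyloxy)-15-[(tert-butyldiphenylsilyl)oxy]-14-oxogermacra-1(10)E,4E,11(13)-trien-12,6-olide, via allylic alcohol 28 (not isolated)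
Conditions: SeO2 (0.5 equiv), t-BuOOH (2.5 equiv), CH2Cl2, 0 °C → rt; then MnO2, CH2Cl2, rt
Reagents that add atoms: tert-butyl hydroperoxide (oxygen atom relayed through SeO2), CC(C)(C)OO
Why: Riley allylic oxidation (ene reaction then [2,3]-sigmatropic shift) attacks the most electron-rich alkene C1=C10 at its methyl group and places the new oxygen trans to C2, which is the ring-cis geometry already present, and MnO2 takes the allylic alcohol on to the enal.

Step 16
Reactants: 29 (6R,7S,8S,9S)-8,9-bis(angeloyloxy)-15-[(tert-butyldiphenylsilyl)oxy]-14-oxogermacra-1(10)E,4E,11(13)-trien-12,6-olide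
Product: 30 (6R,7S,8S,9S)-8,9-bis(angeloyloxy)-15-hydroxy-14-oxogermacra-1(10)E,4E,11(13)-trien-12,6-olide (CNP0139154.1)
Conditions: HF·pyridine, pyridine, THF, 0 °C → rt
Reagents that add atoms: none
Why: Fluoride-mediated cleavage of the TBDPS ether with buffered HF·pyridine frees the C15 alcohol without harming the enal, the angelates or the α-methylene lactone.

## Compound list

1 | but-2-yne-1,4-diol | OCC#CCO | starting material
2 | 4-[(tert-butyldiphenylsilyl)oxy]but-2-yn-1-ol | OCC#CCO[Si](c1ccccc1)(c1ccccc1)C(C)(C)C | intermediate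
3 | sodium bis(2-methoxyethoxy) oxa-aluminacyclopentene ate complex from 2 (Al on the silyloxymethyl-bearing alkene carbon) | [Na+].COCCO[Al-]1(OCCOC)OCC=C1CO[Si](c1ccccc1)(c1ccccc1)C(C)(C)C | intermediate
4 | (2Z)-4-[(tert-butyldiphenylsilyl)oxy]-3-iodobut-2-en-1-ol | OC/C=C(/CO[Si](c1ccccc1)(c1ccccc1)C(C)(C)C)I | intermediate
5 | 1-bromo-3-chloropropane | ClCCCBr | starting material
6 | (3-chloropropyl)zinc bromide | ClCCC[Zn]Br | intermediate
7 | (2E)-3-{[(tert-butyldiphenylsilyl)oxy]methyl}-6-chlorohex-2-en-1-ol | OC/C=C(/CO[Si](c1ccccc1)(c1ccccc1)C(C)(C)C)CCCCl | intermediate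
8 | (2E)-3-{[(tert-butyldiphenylsilyl)oxy]methyl}-6-iodohex-2-en-1-ol | OC/C=C(/CO[Si](c1ccccc1)(c1ccccc1)C(C)(C)C)CCCI | intermediate
9 | [(4E)-4-{[(tert-butyldiphenylsilyl)oxy]methyl}-6-hydroxyhex-4-en-1-yl]triphenylphosphonium iodide | OC/C=C(/CO[Si](c1ccccc1)(c1ccccc1)C(C)(C)C)CCC[P+](c1ccccc1)(c1ccccc1)c1ccccc1.[I-] | intermediate
10 | (2S)-but-3-ene-1,2-diol | OC[C@@H](O)C=C | starting material
11 | (2S)-1,2-bis[(triethylsilyl)oxy]but-3-ene | CC[Si](CC)(CC)OC[C@@H](O[Si](CC)(CC)CC)C=C | intermediate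
12 | (3R)-3,4-bis[(triethylsilyl)oxy]butan-2-one | CC[Si](CC)(CC)OC[C@@H](O[Si](CC)(CC)CC)C(C)=O | intermediate
13 | sodium alkoxide ylide from 9 | [Na+].[O-]C/C=C(/CO[Si](c1ccccc1)(c1ccccc1)C(C)(C)C)CCC=P(c1ccccc1)(c1ccccc1)c1ccccc1 | intermediate
14 | (2E,6Z,8S)-3-{[(tert-butyldiphenylsilyl)oxy]methyl}-7-methyl-8,9-bis[(triethylsilyl)oxy]nona-2,6-dien-1-ol | OC/C=C(/CO[Si](c1ccccc1)(c1ccccc1)C(C)(C)C)CC/C=C(/C)[C@H](O[Si](CC)(CC)CC)CO[Si](CC)(CC)CC | intermediate
15 | (2E,6Z,8S)-3-{[(tert-butyldiphenylsilyl)oxy]methyl}-7-methyl-8,9-bis[(triethylsilyl)oxy]nona-2,6-dienal | O=C/C=C(/CO[Si](c1ccccc1)(c1ccccc1)C(C)(C)C)CC/C=C(/C)[C@H](O[Si](CC)(CC)CC)CO[Si](CC)(CC)CC | intermediate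
16 | 3-methoxyprop-1-yne | COCC#C | starting material
17 | methyl(3-methoxyprop-1-yn-1-yl)zinc | COCC#C[Zn]C | intermediate
18 | (4R,5E,9Z,11S)-6-{[(tert-butyldiphenylsilyl)oxy]methyl}-1-methoxy-10-methyl-11,12-bis[(triethylsilyl)oxy]dodeca-5,9-dien-2-yn-4-ol | COCC#C[C@H](O)/C=C(/CO[Si](c1ccccc1)(c1ccccc1)C(C)(C)C)CC/C=C(/C)[C@H](O[Si](CC)(CC)CC)CO[Si](CC)(CC)CC | intermediate
19 | sodium bis(2-methoxyethoxy) oxa-aluminacyclopentene ate complex from 18 (Al on the methoxymethyl-bearing alkene carbon) | [Na+].COCCO[Al-]1(OCCOC)O[C@H](/C=C(/CO[Si](c2ccccc2)(c2ccccc2)C(C)(C)C)CC/C=C(/C)[C@H](O[Si](CC)(CC)CC)CO[Si](CC)(CC)CC)C=C1COC | intermediate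
20 | (2Z,4R,5E,9Z,11S)-6-{[(tert-butyldiphenylsilyl)oxy]methyl}-2-iodo-1-methoxy-10-methyl-11,12-bis[(triethylsilyl)oxy]dodeca-2,5,9-trien-4-ol | COCC(/I)=C/[C@H](O)/C=C(/CO[Si](c1ccccc1)(c1ccccc1)C(C)(C)C)CC/C=C(/C)[C@H](O[Si](CC)(CC)CC)CO[Si](CC)(CC)CC | intermediate
21 | (5R)-5-[(1E,5Z,7S)-2-{[(tert-butyldiphenylsilyl)oxy]methyl}-6-methyl-7,8-bis[(triethylsilyl)oxy]octa-1,5-dien-1-yl]-3-(methoxymethyl)furan-2(5H)-one | COCC1=C[C@@H](/C=C(/CO[Si](c2ccccc2)(c2ccccc2)C(C)(C)C)CC/C=C(/C)[C@H](O[Si](CC)(CC)CC)CO[Si](CC)(CC)CC)OC1=O | intermediate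
22 | (2S,3Z,7E)-7-{[(tert-butyldiphenylsilyl)oxy]methyl}-8-[(2R)-4-(methoxymethyl)-5-oxo-2,5-dihydrofuran-2-yl]-3-methyl-2-[(triethylsilyl)oxy]octa-3,7-dienal | COCC1=C[C@@H](/C=C(/CO[Si](c2ccccc2)(c2ccccc2)C(C)(C)C)CC/C=C(/C)[C@H](O[Si](CC)(CC)CC)C=O)OC1=O | intermediate
23 | (6R,7R,8S,9S)-15-[(tert-butyldiphenylsilyl)oxy]-8-hydroxy-9-[(triethylsilyl)oxy]germacra-1(10)Z,4E,11(13)-trien-12,6-olide | C=C1C(=O)O[C@@H]2/C=C(/CO[Si](c3ccccc3)(c3ccccc3)C(C)(C)C)CC/C=C(/C)[C@H](O[Si](CC)(CC)CC)[C@@H](O)[C@@H]12 | intermediate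
24 | (6R,7R,8S,9S)-15-[(tert-butyldiphenylsilyl)oxy]-8,9-dihydroxygermacra-1(10)Z,4E,11(13)-trien-12,6-olide | C=C1C(=O)O[C@@H]2/C=C(/CO[Si](c3ccccc3)(c3ccccc3)C(C)(C)C)CC/C=C(/C)[C@H](O)[C@@H](O)[C@@H]12 | intermediate
25 | angelic acid, (2Z)-2-methylbut-2-enoic acid | C/C=C(/C)C(=O)O | starting material
26 | (2Z)-2-methylbut-2-enoic 2,4,6-trichlorobenzoic anhydride | C/C=C(/C)C(=O)OC(=O)c1c(Cl)cc(Cl)cc1Cl | intermediate
27 | (6R,7S,8S,9S)-8,9-bis(angeloyloxy)-15-[(tert-butyldiphenylsilyl)oxy]germacra-1(10)Z,4E,11(13)-trien-12,6-olide | C=C1C(=O)O[C@@H]2/C=C(/CO[Si](c3ccccc3)(c3ccccc3)C(C)(C)C)CC/C=C(/C)[C@H](OC(=O)/C(C)=C\C)[C@@H](OC(=O)/C(C)=C\C)[C@@H]12 | intermediate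
28 | (6R,7S,8S,9S)-8,9-bis(angeloyloxy)-15-[(tert-butyldiphenylsilyl)oxy]-14-hydroxygermacra-1(10)Z,4E,11(13)-trien-12,6-olide | C=C1C(=O)O[C@@H]2/C=C(/CO[Si](c3ccccc3)(c3ccccc3)C(C)(C)C)CC/C=C(/CO)[C@H](OC(=O)/C(C)=C\C)[C@@H](OC(=O)/C(C)=C\C)[C@@H]12 | intermediate
29 | (6R,7S,8S,9S)-8,9-bis(angeloyloxy)-15-[(tert-butyldiphenylsilyl)oxy]-14-oxogermacra-1(10)E,4E,11(13)-trien-12,6-olide | C=C1C(=O)O[C@@H]2/C=C(/CO[Si](c3ccccc3)(c3ccccc3)C(C)(C)C)CC/C=C(/C=O)[C@H](OC(=O)/C(C)=C\C)[C@@H](OC(=O)/C(C)=C\C)[C@@H]12 | intermediate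
30 | (6R,7S,8S,9S)-8,9-bis(angeloyloxy)-15-hydroxy-14-oxogermacra-1(10)E,4E,11(13)-trien-12,6-olide (CNP0139154.1) | C=C1C(=O)O[C@@H]2/C=C(/CO)CC/C=C(/C=O)[C@H](OC(=O)/C(C)=C\C)[C@@H](OC(=O)/C(C)=C\C)[C@@H]12 | target

## Step count and risks

Total step count: 16.
Longest linear sequence: 14 steps (steps 1–4, then 7–16); steps 5–6 prepare the ketone partner.

The three steps most likely to fail:

Step 13 (ketyl macrocyclisation). The ten-membered radical closure is unprecedented on this substrate. It competes with pinacol dimerisation, simple reduction and over-reduction of the product lactone, and the C8 configuration rests on a model. If the closure gives the 8-epimer (8,9-erythro), the fallback sets out from 22: the SmI2 closure is run without the acidic work-up and the 9-O-TES 8-epi alcohol (6R,7R,8R,9S)-15-[(tert-butyldiphenylsilyl)oxy]-8-hydroxy-9-[(triethylsilyl)oxy]germacra-1(10)Z,4E,11(13)-trien-12,6-olide F1 is isolated. C8 is then inverted while the first ester is installed, by Mitsunobu esterification with angelic acid 25 (PPh3, DIAD, toluene), giving the 8-angelate 9-silyl ether F2. HF·pyridine removes the TES group to give the 9-alcohol 8-angelate F3, which is acylated with mixed anhydride 26 as in step 14. The fallback returns to the route at 27.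

Step 15 (allylic oxidation). The C3 methylene on the other trisubstituted alkene could compete, and the oxidation may stall at the alcohol or isomerise the angelates. The fallback sets out from 27 and replaces the selenium ene reaction by an ene-type chlorination with HOCl (Ca(OCl)2, CO2, CH2Cl2/H2O, 0 °C), which gives the rearranged allylic chloride (1-chloro, C10=C14 exo-methylene) F5. An SN2′ oxidation with N-methylmorpholine N-oxide (Ganem type, MeCN, 50 °C) moves the double bond back to C1=C10 and delivers the enal. The fallback returns to the route at 29.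

Step 14 (double angeloylation). The vicinal diol is hindered, the free 8-hydroxyl can translactonise on heating, and angelates isomerise easily. The fallback sets out from 24: both hydroxyls are esterified with 2-[bis(2,2,2-trifluoroethoxy)phosphoryl]propanoic acid (DIC, DMAP, CH2Cl2, 0 °C) to give the bis(phosphonopropanoate) F4. A double Still–Gennari olefination with acetaldehyde (KN(SiMe3)2, 18-crown-6, THF, −78 °C) then builds both (Z)-2-methylbut-2-enoates in place. The fallback returns to the route at 27.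

## Further compounds

F1 | step 13 | (6R,7R,8R,9S)-15-[(tert-butyldiphenylsilyl)oxy]-8-hydroxy-9-[(triethylsilyl)oxy]germacra-1(10)Z,4E,11(13)-trien-12,6-olide (8-epimer of 23) | C=C1C(=O)O[C@@H]2/C=C(/CO[Si](c3ccccc3)(c3ccccc3)C(C)(C)C)CC/C=C(/C)[C@H](O[Si](CC)(CC)CC)[C@H](O)[C@@H]12
F2 | step 13 | (6R,7S,8S,9S)-8-(angeloyloxy)-15-[(tert-butyldiphenylsilyl)oxy]-9-[(triethylsilyl)oxy]germacra-1(10)Z,4E,11(13)-trien-12,6-olide | C=C1C(=O)O[C@@H]2/C=C(/CO[Si](c3ccccc3)(c3ccccc3)C(C)(C)C)CC/C=C(/C)[C@H](O[Si](CC)(CC)CC)[C@@H](OC(=O)/C(C)=C\C)[C@@H]12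
F3 | step 13 | (6R,7S,8S,9S)-8-(angeloyloxy)-15-[(tert-butyldiphenylsilyl)oxy]-9-hydroxygermacra-1(10)Z,4E,11(13)-trien-12,6-olide | C=C1C(=O)O[C@@H]2/C=C(/CO[Si](c3ccccc3)(c3ccccc3)C(C)(C)C)CC/C=C(/C)[C@H](O)[C@@H](OC(=O)/C(C)=C\C)[C@@H]12
F4 | step 14 | 8,9-bis{2-[bis(2,2,2-trifluoroethoxy)phosphoryl]propanoyloxy}-15-[(tert-butyldiphenylsilyl)oxy]germacra-1(10)Z,4E,11(13)-trien-12,6-olide (ring stereocentres as in 24; phosphonate α-carbons epimeric mixture) | C=C1C(=O)O[C@@H]2/C=C(/CO[Si](c3ccccc3)(c3ccccc3)C(C)(C)C)CC/C=C(/C)[C@H](OC(=O)C(C)P(=O)(OCC(F)(F)F)OCC(F)(F)F)[C@@H](OC(=O)C(C)P(=O)(OCC(F)(F)F)OCC(F)(F)F)[C@@H]12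
F5 | step 15 | 8,9-bis(angeloyloxy)-15-[(tert-butyldiphenylsilyl)oxy]-1-chlorogermacra-4E,10(14),11(13)-trien-12,6-olide (ring stereocentres as in 27; C1 epimeric mixture) | C=C1C(=O)O[C@@H]2/C=C(/CO[Si](c3ccccc3)(c3ccccc3)C(C)(C)C)CCC(Cl)C(=C)[C@H](OC(=O)/C(C)=C\C)[C@@H](OC(=O)/C(C)=C\C)[C@@H]12
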